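**Remark on the chemistry:** bromo ester 10 is used as the racemate, so 11 and 12 are racemic. Their only stereocentre becomes the trigonal C2 of 13, so no stereocontrol is needed anywhere in the route.

## Analysis of the target

The target 16 is a flavone: a benzene ring A fused to a 4-pyranone ring C (O1, C2, C3, C4, C4a, C8a), with an unsubstituted phenyl ring B on C2. Ring A is fully substituted (5-OH, 6-, 7- and 8-OMe, C4a, C8a) and ring C carries a methoxy group at C3. Five oxygen substituents must therefore be placed, and exactly one of them left unmethylated. There is no stereocentre; the problems are regiochemical and chemoselective. Ring A, with para-related oxygens at C5 and C8, is easily oxidised to quinones, and its methyl ethers are open to strong Lewis acids, so oxidants and hard acids should be used sparingly. The 5-OH is hydrogen-bonded to the C4 carbonyl, and this peri relationship is what distinguishes O5 from the other four oxygens. The plan rests on the oxidation pattern of ring C: in the diketo tautomer of a 3-hydroxyflavone both C3 and C4 are carbonyl carbons. The C3–C4 bond thus joins two electrophilic centres and can be made directly only if one of them reacts with inverted polarity, which an aldehyde at C4 and an ester at C3 allow.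

## Retrosynthetic reasoning

**O5–CH3.** The free hydroxyl of 16 is the one oxygen peri to the C4 carbonyl. It can be revealed last from the fully methylated flavone 14 by a Lewis acid that chelates between the carbonyl oxygen and O5 (boron chelate 15). All five oxygens can then travel as methyl ethers and no special protecting group is needed at O5.

**O3–CH3.** Removing the methyl group on O3 leads back to flavonol 13. Its enolic 3-hydroxyl is the only acidic site, so the forward methylation needs no selectivity.

**C3–C4 (key disconnection).** Flavonol 13 is the enol of the 2-phenylchroman-3,4-dione 12. Cutting C3–C4 of 12 gives an aryl aldehyde (C4) and a carboxylic ester (C3) joined through O1 and C2, which is compound 11.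

- Why this bond: the usual cuts at O1–C2 or C2–C3 give a ring C that lacks the C3 oxygen or needs an oxidative closure on an oxidation-prone ring A. Cutting C3–C4 gives ring C at its final oxidation level with the C3 oxygen already present.
- What the forward reaction must do: a carbene catalyst has to turn the aldehyde carbon into a nucleophile, which must attack the ester carbonyl in a six-membered closure and expel the alkoxy group. The C2 hydrogen of 12 then makes aromatisation to 13 irreversible.
- Choice of acceptor: the plain methyl ester is kept. An activated aryl ester would be a better acceptor for the acyl anion equivalent, but it would also be attacked by the free carbene and would form a ketene with base.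

**O1–C2.** The ether bond of 11 is cut between the phenol oxygen and the benzylic carbon, giving salicylaldehyde 9 and the alpha-bromo ester 10. The forward step is an SN2 displacement at an activated secondary carbon that has no beta-hydrogen.

**C4a–CHO.** The formyl group of 9 is removed to give phenol 7. Compound 7 has a single unsubstituted ring carbon, ortho to the hydroxyl, so the forward formylation (through benzylic alcohol 8) has no regiochemical choice.

**C8a–O.** The hydroxyl of 7 is traced to a ring hydrogen of 4 through aryllithium 5 and boronate 6. Compound 4 is symmetric and its two ring hydrogens are equivalent, so metalation gives one product. One of these two carbons becomes C8a and the other, in the next step, C4a.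

**O–CH3 and C–O.** Compound 4 is the methyl ether of phenol 3, and 3 comes from the commodity aldehyde 1 by exchange of the formyl group for hydroxyl through aryl formate 2. This gives the 1,2,3,4-tetraoxygenated benzene without any C–H oxidation.

## Alternatives that were turned down

**Alternative 1:** disconnection of the C4–C4a bond.
- Forward key step: the cationic monovalent gold complex Ph3PAuNTf2 activates the terminal alkyne of the racemic aryl 1-phenylpropargyl ether A2, which phenol 7 would give in one step. The single unsubstituted ring carbon, ortho to the ether oxygen, attacks in a 6-endo-dig hydroarylation to give the racemic 2H-chromene A1.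
- For it: this reaction type is well established for aryl propargyl ethers, which the chosen key step is not. The arene is strongly nucleophilic and has only one carbon left to react.
- Against it: A1 has ring C at too low an oxidation level and lacks the C3 oxygen. The C3=C4 bond would have to be dihydroxylated and both new carbinol carbons oxidised before 13 is reached, on a molecule whose ring A is itself readily oxidised. The C–O bond of A2 is both benzylic and propargylic and can ionise under the Lewis-acidic catalyst. A1, a 2-aryl-2H-chromene, is prone to electrocyclic ring opening.
- Comparison: four steps from 7 to 13 instead of three, with the risk moved from one ring closure to a series of oxidations. The chosen strategy has weaker precedent but forms ring C at the final oxidation level and uses no oxidant after step 3.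

**Alternative 2:** disconnection of C4a–C4, C4–C3 and O1–C2 in one operation.
- Forward key step: PdCl2(PPh3)2 and a secondary amine base would effect a carbonylative Sonogashira coupling of the symmetric iodoresorcinol A4 with phenylacetylene A5. One flanking hydroxyl would then add to the ynone in a 6-endo closure to give 5-hydroxy-6,7,8-trimethoxyflavone A3.
- For it: it is the most convergent of the plans. The symmetry of A4 removes any regiochemical question, the second hydroxyl emerges directly as the free 5-OH, and carbonylative annulations of ortho-iodophenols are known chemistry. On convergence and precedent it is stronger than the chosen strategy.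
- Against it: A3 has no oxygen at C3. Adding it later means protecting the 5-OH, functionalising and oxidising C3, methylating and deprotecting, about four steps on the finished flavone. A4 is not a catalogue compound and needs its own multistep synthesis. Oxidative addition of zerovalent palladium into a C–I bond flanked by two free hydroxyls on an electron-rich ring is slow, and 5-exo closure to an aurone competes.
- Comparison: the C3 oxygen that it leaves out is delivered by the chosen C3–C4 closure as part of the ring-forming event.

**Alternative 3:** disconnection of the O1–C8a bond.
- Forward key step: (NH4)2Ce(NO3)6 would oxidise the para-related methoxy pair of the tetramethoxyphenyl diketone A7 to the acylquinone A8. The enol oxygen of the benzoyl group then adds to the quinone C–H carbon in an oxa-Michael closure, and tautomerisation gives the hydroquinone 5,8-dihydroxy-3,6,7-trimethoxyflavone A6.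
- For it: A7 already carries the 3-methoxy group and should come from 4 in about two steps. A6 needs only methylation of the unchelated 8-OH to become 16. This is probably the shortest plan, about two steps shorter than the chosen route, and on step count it is stronger.
- Against it: tetravalent cerium meets three oxidisable sites at once: the tetramethoxyarene, the enolised diketone and the product A6. A6 is oxidised more easily than A7 and can also be dehydrogenated by A8, so over-oxidation to a flavone-5,8-quinone is hard to prevent. A8 is a very strong electrophile and would be intercepted by nucleophiles of the aqueous medium in competition with the enol oxygen.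
- Comparison: the chosen strategy is longer, but it uses no oxidant on the electron-rich ring once phenol 7 is made, and all its intermediates are stable. Its selectivity is fixed by constitution (one free ring carbon, one aldehyde), not by relative rates of oxidation.

Key step: step 6

## Route

Step 1
Reactants: 1 2,3,4-trimethoxybenzaldehyde
Product: 3 2,3,4-trimethoxyphenol, via aryl formate 2 (not isolated)
Conditions: 30% H2O2, cat. H2SO4, MeOH, rt
Reagents that add atoms: hydrogen peroxide, OO
Why: Dakin-type Baeyer–Villiger oxidation; the aryl group, made electron-rich by the ortho and para methoxy groups, migrates to the peroxide oxygen in preference to hydride, and formate 2 is methanolysed in the same pot under the acid catalyst.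

Step 2
Reactants: 3 2,3,4-trimethoxyphenol
Product: 4 1,2,3,4-tetramethoxybenzene
Conditions: MeI, K2CO3, acetone, reflux
Reagents that add atoms: iodomethane, CI
Why: Williamson O-methylation; the phenoxide oxygen is the only nucleophilic site.

Step 3
Reactants: 4 1,2,3,4-tetramethoxybenzene
Product: 7 2,3,4,5-tetramethoxyphenol, via aryllithium 5 (not isolated), via boronate ester 6 (not isolated)
Conditions: n-BuLi, TMEDA, THF, 0 °C to rt; B(OMe)3, −78 °C to rt; AcOH, 30% H2O2, 0 °C to rt
Reagents that add atoms: hydrogen peroxide, OO
Why: Directed ortho-metalation next to a methoxy group; the two ring hydrogens of 4 are equivalent by symmetry, so only aryllithium 5 can form. Borylation to 6 and peroxide-induced 1,2-shift of the aryl group from boron to oxygen then give the phenol.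

Step 4
Reactants: 7 2,3,4,5-tetramethoxyphenol
Product: 9 2-hydroxy-3,4,5,6-tetramethoxybenzaldehyde, via salicyl alcohol 8 (not isolated)
Conditions: MgCl2, Et3N, (CH2O)n, MeCN, reflux; then 1 M HCl
Reagents that add atoms: formaldehyde (as paraformaldehyde), C=O
Why: Magnesium-mediated ortho-formylation (Casnati–Skattebøl); the magnesium phenoxide delivers formaldehyde to the ortho carbon through a chelate, and the benzylic alkoxide 8 is oxidised by a second formaldehyde through hydride transfer. Only one ring carbon is unsubstituted, so the position is fixed.

Step 5
Reactants: 9 2-hydroxy-3,4,5,6-tetramethoxybenzaldehyde; 10 methyl 2-bromo-2-phenylacetate (racemic)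
Product: 11 methyl 2-(2-formyl-3,4,5,6-tetramethoxyphenoxy)-2-phenylacetate (racemic)
Conditions: K2CO3, DMF, rt
Reagents that add atoms: none
Why: Williamson ether synthesis; the phenoxide displaces bromide from a benzylic alpha-bromo ester, an activated secondary electrophile without beta-hydrogens. Mild carbonate base at room temperature should keep the product from enolising and closing onto its own aldehyde.

Step 6
Reactants: 11 methyl 2-(2-formyl-3,4,5,6-tetramethoxyphenoxy)-2-phenylacetate (racemic)
Product: 13 3-hydroxy-5,6,7,8-tetramethoxyflavone (3-hydroxy-5,6,7,8-tetramethoxy-2-phenyl-4H-chromen-4-one), via chroman-3,4-dione 12 (not isolated)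
Conditions: 2-(pentafluorophenyl)-6,7-dihydro-5H-pyrrolo[2,1-c][1,2,4]triazol-2-ium tetrafluoroborate (20 mol %), DBU (1.3 equiv), 4 Å MS, toluene, 60 °C, argon; then 1 M HCl
Reagents that add atoms: none
Why: Proposed new method: DBU frees the triazolylidene, which adds to the formyl carbon of 11, and proton transfer gives the enaminol (Breslow intermediate) whose nucleophilic carbon is the future C4. This carbon attacks the ester carbonyl, the future C3, in a 6-exo-trig closure that forms the C3–C4 bond and ring C; loss of methanol and release of the carbene from the adduct give dione 12. Base then removes the C2 hydrogen of 12, which is flanked by phenyl, ether oxygen and ketone, and the resulting enol is the aromatic 4-pyranone 13; this tautomerisation is irreversible and pulls the preceding equilibria forward, and because 13 is held as its DBU salt until the acidic work-up, more than one equivalent of base is used. The closest known reaction types are the carbene-catalysed intramolecular crossed benzoin of 2-(2-oxoalkoxy)benzaldehydes to 3-hydroxychroman-4-ones and the related addition of such acyl anion equivalents to a pendant nitrile, which gives 3-aminochromones; an ester as acceptor has not been established. No stereocentre is formed, and the racemic centre of 11 ends as the trigonal C2. Chemoselectivity rests on the substrate: only the formyl group can form an acyl anion equivalent, the methyl ester (unlike an aryl ester) is not acylated by the carbene, and the competing aldol adduct of the ester enolate, a 2,3-dihydrobenzofuran-3-ol with a quaternary C2, cannot dehydrate and reverts. The compact bicyclic N-pentafluorophenyl carbene is chosen because the aldehyde sits between two ortho oxygen substituents, and air and water are excluded to prevent oxidation of the enaminol and hydrolysis of the ester.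

Step 7
Reactants: 13 3-hydroxy-5,6,7,8-tetramethoxyflavone
Product: 14 3,5,6,7,8-pentamethoxyflavone
Conditions: MeI, K2CO3, acetone, reflux
Reagents that add atoms: iodomethane, CI
Why: Williamson O-methylation of the enolic 3-hydroxyl, the only acidic group in 13.

Step 8
Reactants: 14 3,5,6,7,8-pentamethoxyflavone
Product: 16 5-hydroxy-3,6,7,8-tetramethoxyflavone (target), via boron chelate 15 (not isolated)
Conditions: BCl3 (1.5 equiv), CH2Cl2, −78 to 0 °C; then aq. HCl, MeOH, rt
Reagents that add atoms: none
Why: Chelation-controlled Lewis acid ether cleavage; BCl3 bridges the C4 carbonyl oxygen and the peri 5-methoxy oxygen in a six-membered chelate, chloride removes that methyl group by SN2, and chelate 15 is hydrolysed on work-up. The 3-methoxy group could only form a less favourable five-membered chelate, and the 6-, 7- and 8-methoxy groups have no carbonyl partner.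

## Compound list

1 | 2,3,4-trimethoxybenzaldehyde | COc1ccc(C=O)c(OC)c1OC | starting material
2 | 2,3,4-trimethoxyphenyl formate (formed in the flask, not isolated) | COc1ccc(OC=O)c(OC)c1OC | intermediate
3 | 2,3,4-trimethoxyphenol | COc1ccc(O)c(OC)c1OC | intermediate
4 | 1,2,3,4-tetramethoxybenzene | COc1ccc(OC)c(OC)c1OC | intermediate
5 | (2,3,4,5-tetramethoxyphenyl)lithium (formed in the flask, not isolated) | [Li]c1cc(OC)c(OC)c(OC)c1OC | intermediate
6 | dimethyl (2,3,4,5-tetramethoxyphenyl)boronate (formed in the flask, not isolated) | COB(OC)c1cc(OC)c(OC)c(OC)c1OC | intermediate
7 | 2,3,4,5-tetramethoxyphenol | COc1cc(O)c(OC)c(OC)c1OC | intermediate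
8 | 2-(hydroxymethyl)-3,4,5,6-tetramethoxyphenol, held as its magnesium phenoxide ArOMgCl (formed in the flask, not isolated) | COc1c(CO)c(O)c(OC)c(OC)c1OC | intermediate
9 | 2-hydroxy-3,4,5,6-tetramethoxybenzaldehyde | COc1c(C=O)c(O)c(OC)c(OC)c1OC | intermediate
10 | methyl 2-bromo-2-phenylacetate (racemic) | COC(=O)C(Br)c1ccccc1 | starting material
11 | methyl 2-(2-formyl-3,4,5,6-tetramethoxyphenoxy)-2-phenylacetate (racemic) | COC(=O)C(Oc1c(C=O)c(OC)c(OC)c(OC)c1OC)c1ccccc1 | intermediate
12 | 5,6,7,8-tetramethoxy-2-phenylchroman-3,4-dione (racemic; formed in the flask, not isolated) | COc1c(OC)c(OC)c2C(=O)C(=O)C(c3ccccc3)Oc2c1OC | intermediate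
13 | 3-hydroxy-5,6,7,8-tetramethoxyflavone | COc1c(OC)c(OC)c2c(=O)c(O)c(-c3ccccc3)oc2c1OC | intermediate
14 | 3,5,6,7,8-pentamethoxyflavone | COc1c(OC)c(OC)c2c(=O)c(OC)c(-c3ccccc3)oc2c1OC | intermediate
15 | 5-(dichloroboryloxy)-3,6,7,8-tetramethoxyflavone, boron chelated by the C4 carbonyl (formed in the flask, not isolated) | COc1c(OC)c(OB(Cl)Cl)c2c(=O)c(OC)c(-c3ccccc3)oc2c1OC | intermediate
16 | 5-hydroxy-3,6,7,8-tetramethoxyflavone | COc1c(OC)c(O)c2c(=O)c(OC)c(-c3ccccc3)oc2c1OC | target

## Step count and least certain steps

Total step count: 8. Longest linear sequence: 8 steps, from 1 to 16; bromo ester 10 is bought.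

**Step 6 (key step, proposed new method).**
- What may go wrong: C–C bond formation at the weakly electrophilic methyl ester may be slower than the side reactions of the enaminol, namely oxidation by traces of air and intermolecular benzoin coupling. Carbene addition to the di-ortho-substituted aldehyde may itself be sluggish. Under stoichiometric DBU the ester enolate can drain 11 through the aldol adduct, which at higher temperature can lose the ester carbon irreversibly by lactonisation and decarboxylation.
- Fallback (known chemistry): it sets out from phenol 7 and returns to the route at 14. Phenol 7 would undergo Hoesch acylation at its only free ring carbon with methoxyacetonitrile (ZnCl2, HCl gas, Et2O, 0 °C) to give the ketimine 1-(2-hydroxy-3,4,5,6-tetramethoxyphenyl)-2-methoxyethan-1-imine F1 as its hydrochloride. Hot water would hydrolyse this to the ketone 1-(2-hydroxy-3,4,5,6-tetramethoxyphenyl)-2-methoxyethan-1-one F2. O-Benzoylation (BzCl, pyridine) would give 2-(methoxyacetyl)-3,4,5,6-tetramethoxyphenyl benzoate F3. Baker–Venkataraman rearrangement (KOH, pyridine, 50 °C) would give the diketone 1-(2-hydroxy-3,4,5,6-tetramethoxyphenyl)-2-methoxy-3-phenylpropane-1,3-dione F4, and cyclodehydration (H2SO4, AcOH) would give 14, from which step 8 finishes the synthesis. Ring C is closed here through the O1–C2 bond, independently of carbene chemistry.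

**Step 5 (O-alkylation).**
- What may go wrong: the phenoxide of 9 is hindered and hydrogen-bonded, so alkylation may be slow. The product carries an acidic C–H and may undergo base-induced intramolecular aldol closure, or ester hydrolysis, under prolonged exposure to carbonate.
- Fallback: from 9 directly to 11 by Mitsunobu etherification with racemic methyl mandelate (PPh3, DIAD, THF, 0 °C to rt). The alcohol partner is activated under neutral conditions, so no enolisable product meets a base. This fallback makes no new compound.

**Step 4 (ortho-formylation).**
- What may go wrong: formylation at a carbon flanked by two oxygen substituents may stall at the hydroxymethyl stage, and the benzylic intermediate may condense with a second phenol molecule.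
- Fallback: from 7 back to 9 by a metalation route. Protection of 7 (MOMCl, i-Pr2NEt, CH2Cl2) would give 1,2,3,4-tetramethoxy-5-(methoxymethoxy)benzene F5. Directed ortho-lithiation (n-BuLi, THF, −78 to 0 °C) at the only ring hydrogen would give [2-(methoxymethoxy)-3,4,5,6-tetramethoxyphenyl]lithium F6, and quenching with DMF would give 2-(methoxymethoxy)-3,4,5,6-tetramethoxybenzaldehyde F7. Acidic methanolysis (HCl, MeOH) would return 9.

**Step 8 (selective demethylation).**
- What may go wrong: over-demethylation, either at the 3-methoxy group through the five-membered chelate or at the 6-methoxy group next to the newly freed phenol.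
- Fallback: the order of the last two operations is reversed; it sets out from 13 and returns at 16. Treatment of 13 with AlCl3 in MeCN at 50 °C would cleave the 5-methyl ether while O3 is still a free hydroxyl, giving 3,5-dihydroxy-6,7,8-trimethoxyflavone F8. Methylation with one equivalent of MeI (K2CO3, acetone, rt) should then take place at the 3-hydroxyl only, because the 5-hydroxyl is held in the stronger hydrogen bond to the carbonyl and is the least reactive phenol of a flavone. This removes the 3-methoxy cleavage risk; it does not by itself address cleavage at C6.

## Further compounds

F1 | step 6 | 1-(2-hydroxy-3,4,5,6-tetramethoxyphenyl)-2-methoxyethan-1-imine (as hydrochloride in the flask) | COCC(=N)c1c(O)c(OC)c(OC)c(OC)c1OC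
F2 | step 6 | 1-(2-hydroxy-3,4,5,6-tetramethoxyphenyl)-2-methoxyethan-1-one | COCC(=O)c1c(O)c(OC)c(OC)c(OC)c1OC
F3 | step 6 | 2-(methoxyacetyl)-3,4,5,6-tetramethoxyphenyl benzoate | COCC(=O)c1c(OC(=O)c2ccccc2)c(OC)c(OC)c(OC)c1OC
F4 | step 6 | 1-(2-hydroxy-3,4,5,6-tetramethoxyphenyl)-2-methoxy-3-phenylpropane-1,3-dione (racemic, enolisable) | COC(C(=O)c1ccccc1)C(=O)c1c(O)c(OC)c(OC)c(OC)c1OC
F0 | step 5 | none | none
F5 | step 4 | 1,2,3,4-tetramethoxy-5-(methoxymethoxy)benzene | COCOc1cc(OC)c(OC)c(OC)c1OC
F6 | step 4 | [2-(methoxymethoxy)-3,4,5,6-tetramethoxyphenyl]lithium | [Li]c1c(OCOC)c(OC)c(OC)c(OC)c1OC
F7 | step 4 | 2-(methoxymethoxy)-3,4,5,6-tetramethoxybenzaldehyde | COCOc1c(C=O)c(OC)c(OC)c(OC)c1OC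
F8 | step 8 | 3,5-dihydroxy-6,7,8-trimethoxyflavone | COc1c(OC)c(O)c2c(=O)c(O)c(-c3ccccc3)oc2c1OC
A1 | alternative 1 | 5,6,7,8-tetramethoxy-2-phenyl-2H-chromene (racemic) | COc1c(OC)c(OC)c2C=CC(c3ccccc3)Oc2c1OC
A2 | alternative 1 | 1,2,3,4-tetramethoxy-5-[(1-phenylprop-2-yn-1-yl)oxy]benzene (racemic) | C#CC(Oc1cc(OC)c(OC)c(OC)c1OC)c1ccccc1
A3 | alternative 2 | 5-hydroxy-6,7,8-trimethoxyflavone | COc1c(OC)c(O)c2c(=O)cc(-c3ccccc3)oc2c1OC
A4 | alternative 2 | 2-iodo-4,5,6-trimethoxybenzene-1,3-diol | COc1c(OC)c(O)c(I)c(O)c1OC
A5 | alternative 2 | phenylacetylene | C#Cc1ccccc1
A6 | alternative 3 | 5,8-dihydroxy-3,6,7-trimethoxyflavone | COc1c(OC)c(O)c2c(=O)c(OC)c(-c3ccccc3)oc2c1O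
A7 | alternative 3 | 2-methoxy-1-phenyl-3-(2,3,4,5-tetramethoxyphenyl)propane-1,3-dione (racemic, enolisable) | COC(C(=O)c1ccccc1)C(=O)c1cc(OC)c(OC)c(OC)c1OC
A8 | alternative 3 | 2,3-dimethoxy-5-(2-methoxy-3-oxo-3-phenylpropanoyl)cyclohexa-2,5-diene-1,4-dione | COC(C(=O)c1ccccc1)C(=O)C1=CC(=O)C(OC)=C(OC)C1=O
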